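The six-membered carbocycle is traced back to benzoic acid: the tertiary carbinol C1 with its one-carbon branch C7, the cis oxygen on C2 and the C3=C4 alkene are the footprint of an enzymatic cis-dihydroxylation across the ipso/ortho bond. In one operation this whole-cell oxidation dearomatises the flat, achiral acid, sets C1 and C2 as a single enantiomer and leaves C5=C6 as a handle. The carboxyl carbon is then reduced to C7, two benzoates are installed, the free C1 hydroxyl steers epoxidation of C5=C6, and a third benzoic acid opens the oxirane at allylic C5 with inversion to give the trans C5 benzoate/C6 alcohol.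

Key step: step 1

Remarks on the chemistry:
- Ring atoms are numbered as in the target throughout: C1 is the quaternary carbinol, C2 its cis-oxygenated neighbour, C3=C4 the alkene, then C5 and C6; C7 is the exocyclic carbon.
- In step 1 the reducing equivalents (NADH) are assumed to be regenerated by the cells from the carbon source, so dioxygen is the only stoichiometric reagent counted.
- Step 4 consumes two equivalents of benzoyl chloride 5, one for the C7 hydroxyl and one for the C2 hydroxyl; the second equivalent is therefore also entered under the reagents that add atoms.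
- The descriptor at C1 is S in the acid and ester, R in the triol, dibenzoate and epoxide, and S again in the target. This reflects only the changing CIP ranking of its substituents; no bond at C1 is broken after step 1. The triol is accordingly named (1R,2R).

Step 1
Reactants: 1 benzoic acid
Product: 2 (1S,2R)-1,2-dihydroxycyclohexa-3,5-diene-1-carboxylic acid
Conditions: Cupriavidus necator B9 (Ralstonia eutropha B9; benzoate 1,2-dioxygenase active, cis-diol dehydrogenase absent), whole cells, benzoate fed as sodium salt, air, mineral salts medium with fructose, pH 7, 30 °C; cells removed, broth concentrated, acidified to pH 3 at 0 °C, EtOAc extraction, kept cold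
Reagents that add atoms: dioxygen, O=O
Why: The reductase and Rieske iron–sulfur components pass two electrons from NADH to the mononuclear non-heme iron centre, where divalent iron activates O2 and delivers both oxygen atoms to the same face of the ipso/ortho (C1–C2) bond of carboxylate-bound benzoate, the native substrate of the enzyme. The closest known reaction type is microbial arene cis-dihydroxylation as practised with toluene and benzoate dioxygenase strains. No ring is closed; the benzene ring is dearomatised to a cyclohexa-3,5-diene. C1 and C2 are both set by the enzyme active site (catalyst control), which exposes a single face of the anchored arene and should give the (1S,2R) cis-diol. The step needs ipso,ortho regioselectivity, secured by carboxylate binding, and survival of the diol, secured by the missing cis-diol dehydrogenase, which would otherwise rearomatise it to catechol.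

Step 2
Reactants: 2 (1S,2R)-1,2-dihydroxycyclohexa-3,5-diene-1-carboxylic acid
Product: 3 methyl (1S,2R)-1,2-dihydroxycyclohexa-3,5-diene-1-carboxylate
Conditions: TMSCHN2 (1.2 equiv, hexanes), MeOH/toluene 1:3, 0 °C
Reagents that add atoms: trimethylsilyldiazomethane, C[Si](C)(C)C=[N+]=[N-]
Why: Diazoalkane esterification O-methylates the carboxylate without any added acid, so the acid-labile dienediol should neither dehydrate nor decarboxylate, and neither stereocentre is touched.

Step 3
Reactants: 3 methyl (1S,2R)-1,2-dihydroxycyclohexa-3,5-diene-1-carboxylate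
Product: 4 (1R,2R)-1-(hydroxymethyl)cyclohexa-3,5-diene-1,2-diol
Conditions: NaBH4 (2 equiv), EtOH, 0 °C to rt; MeOH quench, evaporation, repeated co-evaporation with MeOH, short silica plug (EtOAc/MeOH); used at once, cold, no acid
Reagents that add atoms: none
Why: Chelation-assisted borohydride reduction of an α-hydroxy ester to the 1,2-diol is fast enough with NaBH4 to leave the unconjugated diene untouched, and since no bond at C1 or C2 is broken both stereocentres are carried through unchanged.

Step 4
Reactants: 4 (1R,2R)-1-(hydroxymethyl)cyclohexa-3,5-diene-1,2-diol; 5 benzoyl chloride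
Product: 6 [(1R,6R)-6-(benzoyloxy)-1-hydroxycyclohexa-2,4-dien-1-yl]methyl benzoate
Conditions: BzCl (2.2 equiv), pyridine (5 equiv), CH2Cl2, −20 to 0 °C
Reagents that add atoms: benzoyl chloride, O=C(Cl)c1ccccc1
Why: Pyridine-mediated O-acylation (nucleophilic acyl substitution) discriminates by steric demand, so the primary C7–OH and the secondary allylic C2–OH should each take up one benzoyl group while the tertiary C1–OH, unreactive at low temperature without DMAP, stays free as the later directing group.

Step 5
Reactants: 6 [(1R,6R)-6-(benzoyloxy)-1-hydroxycyclohexa-2,4-dien-1-yl]methyl benzoate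
Product: 7 [(1S,2R,3R,6S)-3-(benzoyloxy)-2-hydroxy-7-oxabicyclo[4.1.0]hept-4-en-2-yl]methyl benzoate
Conditions: VO(acac)2 (5 mol %), tBuOOH (1.3 equiv, anhydrous in decane), CH2Cl2, 0 °C to rt; aqueous Na2S2O3 quench; used promptly
Reagents that add atoms: tert-butyl hydroperoxide, CC(C)(C)OO
Why: In this vanadium-catalysed hydroxyl-directed epoxidation of an allylic alcohol the vanadate ester of the tertiary C1–OH delivers the peroxide oxygen intramolecularly to the allylic C5=C6 bond on the hydroxyl face, setting C5 and C6 syn to C1–OH, while C3=C4 is only homoallylic and is inductively deactivated by the C2 benzoate.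

Step 6
Reactants: 7 [(1S,2R,3R,6S)-3-(benzoyloxy)-2-hydroxy-7-oxabicyclo[4.1.0]hept-4-en-2-yl]methyl benzoate; 1 benzoic acid
Product: 8 [(1S,2R,5R,6S)-2,5-bis(benzoyloxy)-1,6-dihydroxycyclohex-3-en-1-yl]methyl benzoate (CNP0128482.1)
Conditions: Ti(OiPr)4 (1.5 equiv), PhCO2H (1.5 equiv), CH2Cl2, 0 °C to rt; aqueous potassium sodium tartrate work-up at pH 7
Reagents that add atoms: none
Why: In this Ti(OiPr)4-mediated opening of a 2,3-epoxy alcohol by a carboxylic acid, titanium bridges the C1 alkoxide and the oxirane oxygen and benzoate attacks the remote, allylic carbon C5 in an SN2 sense from the face opposite the oxygen, inverting C5 and leaving the C6–O bond intact, which should give the trans C5–OBz/C6–OH pair.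

Compound list
1 | benzoic acid | OC(=O)c1ccccc1 | starting material
2 | (1S,2R)-1,2-dihydroxycyclohexa-3,5-diene-1-carboxylic acid | OC(=O)[C@@]1(O)[C@H](O)C=CC=C1 | intermediate
3 | methyl (1S,2R)-1,2-dihydroxycyclohexa-3,5-diene-1-carboxylate | COC(=O)[C@@]1(O)[C@H](O)C=CC=C1 | intermediate
4 | (1R,2R)-1-(hydroxymethyl)cyclohexa-3,5-diene-1,2-diol | OC[C@@]1(O)[C@H](O)C=CC=C1 | intermediate
5 | benzoyl chloride | O=C(Cl)c1ccccc1 | starting material
6 | [(1R,6R)-6-(benzoyloxy)-1-hydroxycyclohexa-2,4-dien-1-yl]methyl benzoate (diene dibenzoate; C1–OH and C2–OBz cis, C1–OH free) | O=C(OC[C@@]1(O)[C@H](OC(=O)c2ccccc2)C=CC=C1)c1ccccc1 | intermediate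
7 | [(1S,2R,3R,6S)-3-(benzoyloxy)-2-hydroxy-7-oxabicyclo[4.1.0]hept-4-en-2-yl]methyl benzoate (C5–C6 vinyl oxirane on the face of C1–OH) | O=C(OC[C@@]1(O)[C@H](OC(=O)c3ccccc3)C=C[C@@H]2O[C@H]12)c1ccccc1 | intermediate
8 | [(1S,2R,5R,6S)-2,5-bis(benzoyloxy)-1,6-dihydroxycyclohex-3-en-1-yl]methyl benzoate (C1–OH, C2–OBz and C6–OH cis; C5–OBz trans to C6–OH) | O=C(OC[C@@]1(O)[C@H](OC(=O)c2ccccc2)C=C[C@@H](OC(=O)c2ccccc2)[C@@H]1O)c1ccccc1 | target

Total step count: 6
Longest linear sequence: 6 steps, from benzoic acid 1 to target 8

Steps most likely to fail

1. Step 6 (opening of the oxirane by benzoic acid). Regiocontrol may be lost through attack at C3 in an SN2′ sense or at C6. Isopropoxide may be transferred instead of benzoate. Titanium may also promote acyl migration between the C5 and C6 oxygens. Fallback, setting out from epoxide 7: acid-catalysed hydrolysis (THF/H2O, cat. HClO4, 0 °C), in which water attacks allylic C5 with inversion, should give the trans-5,6-diol [(1S,2R,5R,6S)-2-(benzoyloxy)-1,5,6-trihydroxycyclohex-3-en-1-yl]methyl benzoate F1. Its allylic C5–OH is less hindered than the C6–OH next to quaternary C1, so kinetic monobenzoylation with benzoyl chloride 5 (1.0 equiv, pyridine, CH2Cl2, −40 °C) should return to 8. This separates C–O bond formation from acylation.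

2. Step 5 (hydroxyl-directed epoxidation). Site and face selectivity may erode. The vanadium Lewis acid may open the nascent vinyl oxirane, or ionise the allylic C2 benzoate with rearomatisation. Fallback, setting out from diene dibenzoate 6: stoichiometric OsO4 with TMEDA (CH2Cl2, −78 °C) accepts a hydrogen bond from the tertiary C1–OH through its diamine-bound oxo ligand and should dihydroxylate the allylic C5=C6 bond on the hydroxyl face. Cleavage of the osmate ester (aqueous Na2SO3 or ethylenediamine) would give the all-cis triol [(1S,2R,5S,6S)-2-(benzoyloxy)-1,5,6-trihydroxycyclohex-3-en-1-yl]methyl benzoate F2. A Mitsunobu reaction with benzoic acid 1 (PPh3, DIAD, THF, 0 °C) at the less hindered, allylic C5–OH then inverts C5 and leads directly to 8, bypassing epoxide 7.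

3. Step 3 (reduction to the free triol). The water-soluble triol may be lost during removal of boron salts, and the diene may dimerise or aromatise under traces of acid during isolation. Fallback, setting out from ester 3: silylation of both hydroxyls (TMSCl, imidazole, DMF, 0 °C to rt) should give methyl (1S,2R)-1,2-bis(trimethylsilyloxy)cyclohexa-3,5-diene-1-carboxylate F3. Reduction with iBu2AlH (CH2Cl2, −78 to 0 °C, aqueous potassium sodium tartrate work-up) should give the lipophilic, extractable alcohol [(1R,6R)-1,6-bis(trimethylsilyloxy)cyclohexa-2,4-dien-1-yl]methanol F4. Methanolysis of the silyl ethers (cat. K2CO3, MeOH, 0 °C) returns to triol 4 with only volatile by-products.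

Further compounds
F1 | step 6 | [(1S,2R,5R,6S)-2-(benzoyloxy)-1,5,6-trihydroxycyclohex-3-en-1-yl]methyl benzoate | O=C(OC[C@@]1(O)[C@H](OC(=O)c2ccccc2)C=C[C@@H](O)[C@@H]1O)c1ccccc1
F2 | step 5 | [(1S,2R,5S,6S)-2-(benzoyloxy)-1,5,6-trihydroxycyclohex-3-en-1-yl]methyl benzoate | O=C(OC[C@@]1(O)[C@H](OC(=O)c2ccccc2)C=C[C@H](O)[C@@H]1O)c1ccccc1
F3 | step 3 | methyl (1S,2R)-1,2-bis(trimethylsilyloxy)cyclohexa-3,5-diene-1-carboxylate | COC(=O)[C@@]1(O[Si](C)(C)C)[C@H](O[Si](C)(C)C)C=CC=C1
F4 | step 3 | [(1R,6R)-1,6-bis(trimethylsilyloxy)cyclohexa-2,4-dien-1-yl]methanol | OC[C@@]1(O[Si](C)(C)C)[C@H](O[Si](C)(C)C)C=CC=C1
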